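**Retrosynthetic overview**
1. Target 29 ⇐ phenol acid 26: ortho-oxygenation to the 11,12-quinone, tautomerisation to the C7 quinone methide and closure of the C20→C7 lactone (last ring).
2. 26 ⇐ tricyclic alcohol 22 by C20 oxidation, debenzylation and selective O-acetylation.
3. 22 ⇐ Z-allylic alcohol 21 by a catalytic asymmetric proton-initiated bicyclisation (C4–C5 and C9–C10 bonds; ring A, then ring B, onto the existing arene ring C).
4. 21 ⇐ aldehyde 12 + phosphonium salt 16 + formaldehyde (β-oxido ylide olefination).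
5. 12 ⇐ p-benzoquinone + propanal (organocatalytic α-arylation sets C15), then aryl triflate and Heck reaction with allyl alcohol.

Assumption: tricyclic compounds carry abietane numbering (ring A C1–C5/C10, ring B C5–C10, arene ring C C8–C14, side chain C15–C17, C20 on C10); the target is then (5S,7S,10R,15S)-16-acetoxycarnosol.

**Step 1**
Reactants: 1 p-benzoquinone, 2 propanal
Product: 4 (3S)-3-methyl-2,3-dihydro-1-benzofuran-2,5-diol, via (2S)-2-(2,5-dihydroxyphenyl)propanal 3 (not isolated)
Conditions: (R)-2-{bis[3,5-bis(trifluoromethyl)phenyl](trimethylsilyloxy)methyl}pyrrolidine (10 mol %), EtOH/H2O 1:1, −20 °C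
Reagents that add atoms: none
Why: Enamine-catalysed α-arylation of an aldehyde by conjugate addition to the quinone (Jørgensen-type); the diarylprolinol silyl ether shields one enamine face so that C15 forms as S, and rearomatisation plus hemiacetal closure protect the α-aryl aldehyde from racemisation.

**Step 2**
Reactants: 4 (3S)-3-methyl-2,3-dihydro-1-benzofuran-2,5-diol
Product: 5 (3S)-2-hydroxy-3-methyl-2,3-dihydro-1-benzofuran-5-yl trifluoromethanesulfonate
Conditions: PhNTf2 (1.05 equiv), Et3N (1.2 equiv), CH2Cl2, 0 °C, 1 h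
Reagents that add atoms: N-phenylbis(trifluoromethanesulfonimide), FC(F)(F)S(=O)(=O)N(c1ccccc1)S(=O)(=O)C(F)(F)F
Why: Chemoselective O-triflation of the only phenol (the hemiacetal hydroxyl is less acidic and is not sulfonylated by this mild reagent), run cold and briefly so that the ring-opened aldehyde cannot epimerise C15.

**Step 3**
Reactants: 5 (3S)-2-hydroxy-3-methyl-2,3-dihydro-1-benzofuran-5-yl trifluoromethanesulfonate
Product: 7 4-hydroxy-3-[(2S)-1-hydroxypropan-2-yl]phenyl trifluoromethanesulfonate, via ring-opened aldehyde 6 (not isolated)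
Conditions: NaBH4, MeOH/THF, 0 °C
Reagents that add atoms: none
Why: Borohydride reduction of the lactol through its ring-opened hydroxy aldehyde gives the primary alcohol and frees the C12 phenol; C15 is then no longer next to a carbonyl, and the aryl triflate tolerates NaBH4.

**Step 4**
Reactants: 7 4-hydroxy-3-[(2S)-1-hydroxypropan-2-yl]phenyl trifluoromethanesulfonate
Product: 9 4-(benzyloxy)-3-[(2S)-1-(benzyloxy)propan-2-yl]phenyl trifluoromethanesulfonate, via mono-benzyl ether 8 (not isolated)
Conditions: BnBr (2.4 equiv), NaH (2.3 equiv), tetrabutylammonium iodide (cat.), THF/DMF, 0 → 25 °C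
Reagents that add atoms: benzyl bromide, BrCc1ccccc1
Why: Williamson etherification of the phenoxide and then the alkoxide; NaH is added to the substrate/BnBr mixture so the alkoxide is benzylated faster than it can attack the aryl triflate.

**Step 5**
Reactants: 9 4-(benzyloxy)-3-[(2S)-1-(benzyloxy)propan-2-yl]phenyl trifluoromethanesulfonate, 10 allyl alcohol
Product: 12 3-{4-(benzyloxy)-3-[(2S)-1-(benzyloxy)propan-2-yl]phenyl}propanal, via enol 11 (not isolated)
Conditions: Pd(OAc)2 (5 mol %), P(o-tol)3 (10 mol %), Bu4NCl, NaHCO3, DMF, 70 °C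
Reagents that add atoms: none
Why: Heck arylation of allyl alcohol (Jeffery conditions): insertion at the terminal carbon and β-hydride elimination towards the carbinol give the enol, which tautomerises to the 3-arylpropanal; chloride keeps the neutral pathway (linear product) and benzyl ethers are inert.

**Step 6**
Reactants: 13 methyltriphenylphosphonium bromide, 14 5-bromo-2-methylpent-2-ene
Product: 16 (5-methylhex-4-en-1-yl)triphenylphosphonium bromide, via methylidenetriphenylphosphorane 15 (not isolated)
Conditions: n-BuLi (1.0 equiv), THF, 0 °C; then inverse addition to 14 (1.5 equiv), 0 → 25 °C; salt precipitated with Et2O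
Reagents that add atoms: none
Why: SN2 C-alkylation of a non-stabilised phosphonium ylide by a primary bromide gives the homologous phosphonium salt, inverse addition limiting transylidation.

**Step 7**
Reactants: 16 (5-methylhex-4-en-1-yl)triphenylphosphonium bromide, 12 3-{4-(benzyloxy)-3-[(2S)-1-(benzyloxy)propan-2-yl]phenyl}propanal, 17 formaldehyde
Product: 21 (2Z)-5-{4-(benzyloxy)-3-[(2S)-1-(benzyloxy)propan-2-yl]phenyl}-2-(4-methylpent-3-en-1-yl)pent-2-en-1-ol, via ylide 18 (not isolated), via betaine 19 (not isolated), via β-oxido ylide 20 (not isolated)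
Conditions: 16, n-BuLi (1.05 equiv), THF, 0 °C; 12, −78 °C; n-BuLi (1.05 equiv), −78 → −40 °C; monomeric CH2O (excess, from cracked paraformaldehyde), −40 → 25 °C; aq. NH4Cl
Reagents that add atoms: none
Why: Corey–Schlosser β-oxido ylide (SCOOPY) olefination: the low-temperature betaine is deprotonated, hydroxymethylated by formaldehyde and loses Ph3PO with the oxygen of 12, which places CH2OH cis to the arylethyl chain (Z) stereospecifically.

**Step 8**
Reactants: 21 (2Z)-5-{4-(benzyloxy)-3-[(2S)-1-(benzyloxy)propan-2-yl]phenyl}-2-(4-methylpent-3-en-1-yl)pent-2-en-1-ol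
Product: 22 (5S,10R,15S)-12,16-bis(benzyloxy)abieta-8,11,13-trien-20-ol
Conditions: (S,S)-IDPi (C2-symmetric BINOL-derived imidodiphosphorimidate Brønsted acid, 3,3′-aryl groups, N-triflyl core; 5 mol %; sense of induction to be confirmed, the mirror-image catalyst gives the other series), (CF3)3COH/CHCl3 3:1, −20 °C, 72 h
Reagents that add atoms: none
Why: Proposed new method: the confined chiral acid in a fluorinated alcohol protonates the terminal trisubstituted alkene at C3 inside its pocket and the ion pair collapses through a chair–chair (Stork–Eschenmoser) array in which C5 attacks C4 and the arene carbon C9 (para to the C13 alkyl group, the unhindered ortho position) attacks C10, so anti addition across the Z-alkene gives the trans-fused A/B system with axial CH2OH, the catalyst and not the remote C15 centre fixing C5 as S and C10 as R; the closest known reaction type is the imidodiphosphorimidate-catalysed proton-initiated polyene cyclisation of homofarnesol-type alcohols together with chiral-acid cyclisations of homogeranylarenes, and capture of β-oxygenated tertiary cations by tethered arenes is known from epoxide–arene cyclisations, whereas a central alkene that carries a free allylic hydroxyl (inductively deactivated) combined with an arene terminator under catalyst control has not been shown.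

**Step 9**
Reactants: 22 (5S,10R,15S)-12,16-bis(benzyloxy)abieta-8,11,13-trien-20-ol
Product: 24 (5S,10R,15S)-12,16-bis(benzyloxy)abieta-8,11,13-trien-20-oic acid, via aldehyde 23 (not isolated)
Conditions: nor-AZADO (5 mol %), NaClO2 (3 equiv), NaOCl (2 mol %), MeCN/phosphate buffer pH 6.8, 25 °C
Reagents that add atoms: sodium chlorite, [Na+].[O-]Cl=O
Why: Nitroxyl/chlorite (Zhao-type) oxidation: the small oxoammonium ion takes the hindered neopentyl alcohol to the aldehyde and chlorite takes it on to the acid in one pot, leaving the benzyl ethers and all stereocentres (C10 is quaternary) untouched.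

**Step 10**
Reactants: 24 (5S,10R,15S)-12,16-bis(benzyloxy)abieta-8,11,13-trien-20-oic acid
Product: 25 (5S,10R,15S)-12,16-dihydroxyabieta-8,11,13-trien-20-oic acid
Conditions: H2 (1 atm), Pd/C (10 wt %), EtOAc/MeOH, 25 °C
Reagents that add atoms: none
Why: Hydrogenolysis of both benzyl ethers frees the phenol and the primary alcohol; no other reducible group or epimerisable centre is present.

**Step 11**
Reactants: 25 (5S,10R,15S)-12,16-dihydroxyabieta-8,11,13-trien-20-oic acid
Product: 26 (5S,10R,15S)-16-acetoxy-12-hydroxyabieta-8,11,13-trien-20-oic acid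
Conditions: vinyl acetate (5 equiv), Novozym 435 (immobilised Candida antarctica lipase B), MTBE, 40 °C
Reagents that add atoms: vinyl acetate, CC(=O)OC=C
Why: Lipase-catalysed transesterification with an enol ester acylates only the primary aliphatic hydroxyl (the phenol and the hindered acid on a quaternary carbon are not substrates) and is irreversible because vinyl alcohol leaves as acetaldehyde.

**Step 12**
Reactants: 26 (5S,10R,15S)-16-acetoxy-12-hydroxyabieta-8,11,13-trien-20-oic acid
Product: 29 (5S,7S,10R,15S)-16-acetoxy-11,12-dihydroxyabieta-8,11,13-trien-20,7-olide, via ortho-quinone 27 (not isolated), via quinone methide 28 (not isolated)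
Conditions: (PhSeO)2O (0.7 equiv), THF, 50 °C, 1 h; then 25 °C, 12 h, argon
Reagents that add atoms: benzeneseleninic anhydride, O=[Se](c1ccccc1)O[Se](=O)c1ccccc1
Why: Barton ortho-oxygenation of the phenol gives the 11,12-quinone at the only free ortho carbon, and, as in the carnosic acid to carnosol conversion, it tautomerises to the para-quinone methide (C7=C8) to which the C20 acid adds from the only face it can reach, setting C7 as S and regenerating the catechol.

**Compound list**
1 | p-benzoquinone | O=C1C=CC(=O)C=C1 | starting material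
2 | propanal | CCC=O | starting material
3 | (2S)-2-(2,5-dihydroxyphenyl)propanal | C[C@H](C=O)c1cc(O)ccc1O | intermediate
4 | (3S)-3-methyl-2,3-dihydro-1-benzofuran-2,5-diol (both C2 anomers) | C[C@@H]1C(O)Oc2ccc(O)cc12 | intermediate
5 | (3S)-2-hydroxy-3-methyl-2,3-dihydro-1-benzofuran-5-yl trifluoromethanesulfonate | C[C@@H]1C(O)Oc2ccc(OS(=O)(=O)C(F)(F)F)cc12 | intermediate
6 | 4-hydroxy-3-[(2S)-1-oxopropan-2-yl]phenyl trifluoromethanesulfonate | C[C@H](C=O)c1cc(OS(=O)(=O)C(F)(F)F)ccc1O | intermediate
7 | 4-hydroxy-3-[(2S)-1-hydroxypropan-2-yl]phenyl trifluoromethanesulfonate | C[C@H](CO)c1cc(OS(=O)(=O)C(F)(F)F)ccc1O | intermediate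
8 | 4-(benzyloxy)-3-[(2S)-1-hydroxypropan-2-yl]phenyl trifluoromethanesulfonate | C[C@H](CO)c1cc(OS(=O)(=O)C(F)(F)F)ccc1OCc1ccccc1 | intermediate
9 | 4-(benzyloxy)-3-[(2S)-1-(benzyloxy)propan-2-yl]phenyl trifluoromethanesulfonate | C[C@H](COCc1ccccc1)c1cc(OS(=O)(=O)C(F)(F)F)ccc1OCc1ccccc1 | intermediate
10 | allyl alcohol (prop-2-en-1-ol) | C=CCO | starting material
11 | 3-{4-(benzyloxy)-3-[(2S)-1-(benzyloxy)propan-2-yl]phenyl}prop-1-en-1-ol (enol, E/Z) | C[C@H](COCc1ccccc1)c1cc(CC=CO)ccc1OCc1ccccc1 | intermediate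
12 | 3-{4-(benzyloxy)-3-[(2S)-1-(benzyloxy)propan-2-yl]phenyl}propanal | C[C@H](COCc1ccccc1)c1cc(CCC=O)ccc1OCc1ccccc1 | intermediate
13 | methyltriphenylphosphonium bromide | C[P+](c1ccccc1)(c1ccccc1)c1ccccc1.[Br-] | starting material
14 | 5-bromo-2-methylpent-2-ene | CC(C)=CCCBr | starting material
15 | methylidenetriphenylphosphorane | C=P(c1ccccc1)(c1ccccc1)c1ccccc1 | intermediate
16 | (5-methylhex-4-en-1-yl)triphenylphosphonium bromide | CC(C)=CCCC[P+](c1ccccc1)(c1ccccc1)c1ccccc1.[Br-] | intermediate
17 | formaldehyde (monomer, from paraformaldehyde) | C=O | starting material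
18 | (5-methylhex-4-en-1-ylidene)triphenylphosphorane | CC(C)=CCCC=P(c1ccccc1)(c1ccccc1)c1ccccc1 | intermediate
19 | 1-{4-(benzyloxy)-3-[(2S)-1-(benzyloxy)propan-2-yl]phenyl}-8-methyl-4-(triphenylphosphonio)non-7-en-3-olate, lithium bromide adduct (betaine, C3/C4 mixture) | C[C@H](COCc1ccccc1)c1cc(CCC([O-])C(CCC=C(C)C)[P+](c2ccccc2)(c2ccccc2)c2ccccc2)ccc1OCc1ccccc1.[Li+].[Br-] | intermediate
20 | lithium 1-{4-(benzyloxy)-3-[(2S)-1-(benzyloxy)propan-2-yl]phenyl}-8-methyl-4-(triphenylphosphoranylidene)non-7-en-3-olate (β-oxido ylide) | C[C@H](COCc1ccccc1)c1cc(CCC([O-])C(CCC=C(C)C)=P(c2ccccc2)(c2ccccc2)c2ccccc2)ccc1OCc1ccccc1.[Li+] | intermediate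
21 | (2Z)-5-{4-(benzyloxy)-3-[(2S)-1-(benzyloxy)propan-2-yl]phenyl}-2-(4-methylpent-3-en-1-yl)pent-2-en-1-ol | C[C@H](COCc1ccccc1)c1cc(CC/C=C(\CO)CCC=C(C)C)ccc1OCc1ccccc1 | intermediate
22 | (5S,10R,15S)-12,16-bis(benzyloxy)abieta-8,11,13-trien-20-ol | C[C@H](COCc1ccccc1)c1cc2c(cc1OCc1ccccc1)[C@@]1(CO)CCCC(C)(C)[C@@H]1CC2 | intermediate
23 | (5S,10R,15S)-12,16-bis(benzyloxy)abieta-8,11,13-trien-20-al | C[C@H](COCc1ccccc1)c1cc2c(cc1OCc1ccccc1)[C@@]1(C=O)CCCC(C)(C)[C@@H]1CC2 | intermediate
24 | (5S,10R,15S)-12,16-bis(benzyloxy)abieta-8,11,13-trien-20-oic acid | C[C@H](COCc1ccccc1)c1cc2c(cc1OCc1ccccc1)[C@@]1(C(=O)O)CCCC(C)(C)[C@@H]1CC2 | intermediate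
25 | (5S,10R,15S)-12,16-dihydroxyabieta-8,11,13-trien-20-oic acid | C[C@H](CO)c1cc2c(cc1O)[C@@]1(C(=O)O)CCCC(C)(C)[C@@H]1CC2 | intermediate
26 | (5S,10R,15S)-16-acetoxy-12-hydroxyabieta-8,11,13-trien-20-oic acid | CC(=O)OC[C@@H](C)c1cc2c(cc1O)[C@@]1(C(=O)O)CCCC(C)(C)[C@@H]1CC2 | intermediate
27 | (5S,10R,15S)-16-acetoxy-11,12-dioxoabieta-8,13-dien-20-oic acid | CC(=O)OC[C@@H](C)C1=CC2=C(C(=O)C1=O)[C@@]1(C(=O)O)CCCC(C)(C)[C@@H]1CC2 | intermediate
28 | (5S,10R,15S)-16-acetoxy-11-hydroxy-12-oxoabieta-7,9(11),13-trien-20-oic acid (para-quinone methide) | CC(=O)OC[C@@H](C)C1=CC2=CC[C@H]3C(C)(C)CCC[C@]3(C(=O)O)C2=C(O)C1=O | intermediate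
29 | (5S,7S,10R,15S)-16-acetoxy-11,12-dihydroxyabieta-8,11,13-trien-20,7-olide (CNP0105472.1) | CC(=O)OC[C@@H](C)c1cc2c(c(O)c1O)[C@@]13CCCC(C)(C)[C@@H]1C[C@@H]2OC3=O | target

**Step count**
Total: 12 steps. Longest linear sequence: 11 steps (steps 1–5, then 7–12); step 6 is a one-step side branch.

**Steps most likely to fail**

Step 8 (the new bicyclisation). Possible failures are a stall after ring A, ionisation of the allylic alcohol, a 1,2-hydride shift of the β-hydroxy cation to an aldehyde, or low catalyst control. The fallback uses known radical chemistry at the ester oxidation level; it sets out from aldehyde 12 (with bromide 14) and comes back at 25. Commercial benzyl diethylphosphonoacetate is alkylated with 14 (NaH, DMF) to benzyl 2-(diethoxyphosphoryl)-6-methylhept-5-enoate F1. Horner–Wadsworth–Emmons reaction of F1 with 12 (NaH, THF) gives benzyl (2E)-5-{4-(benzyloxy)-3-[(2S)-1-(benzyloxy)propan-2-yl]phenyl}-2-(4-methylpent-3-en-1-yl)pent-2-enoate F2, whose double-bond geometry does not matter here. A hydrogen-atom-transfer-initiated radical bicyclisation (Co(salen) catalyst, N-fluoro-2,4,6-trimethylpyridinium tetrafluoroborate, PhSiH3, HFIP, 0 °C) then forms the tertiary C4 radical, closes ring A by 6-endo addition to C5 and closes ring B by addition of the α-ester radical to C9. This gives trans-fused benzyl (5S,10R,15S)-12,16-bis(benzyloxy)abieta-8,11,13-trien-20-oate F3 together with its (5R,10S) diastereomer, since nothing controls the core relative to C15; the two are separated by preparative HPLC. H2 over Pd/C removes all three benzyl groups from F3 and gives 25, so steps 9 and 10 are skipped. The cost is half of the material and the loss of catalyst control over C5 and C10.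

Step 12 (oxygenation/lactonisation cascade). C11 is hindered, the product catechol can be over-oxidised (a dithionite wash returns it), and tautomerisation through C15–H instead of C7–H would erode C15. The fallback separates lactone formation from oxygenation; it sets out from 26 and comes back at 29. DDQ (dioxane, 25 °C) dehydrogenates the para-hydroxybenzylic C7–H to the para-quinone methide, which the C20 acid traps to give (5S,7S,10R,15S)-16-acetoxy-12-hydroxyabieta-8,11,13-trien-20,7-olide F4. Teuber oxidation of F4 with (KSO3)2NO (acetone/phosphate buffer) gives (5S,7S,10R,15S)-16-acetoxy-11,12-dioxoabieta-8,13-dien-20,7-olide F5, which can no longer rearrange. Reduction of F5 with aqueous Na2S2O4 gives 29.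

Step 7 (β-oxido ylide olefination). It needs exact low-temperature control, and step 6 can give dialkylated salt. The fallback builds the alkene at the ester level and reduces; it sets out from 12 (with 14) and comes back at 21. Commercial methyl bis(2,2,2-trifluoroethyl)phosphonoacetate is alkylated with 14 (NaH, DMF) to methyl 2-[bis(2,2,2-trifluoroethoxy)phosphoryl]-6-methylhept-5-enoate F6. Still–Gennari olefination of 12 with F6 (KHMDS, 18-crown-6, THF, −78 °C) gives methyl (2Z)-5-{4-(benzyloxy)-3-[(2S)-1-(benzyloxy)propan-2-yl]phenyl}-2-(4-methylpent-3-en-1-yl)pent-2-enoate F7. Reduction of F7 with i-Bu2AlH (CH2Cl2, −78 °C) gives 21 with the geometry retained, at the cost of one extra step.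

**Further compounds**
F1 | step 8 | benzyl 2-(diethoxyphosphoryl)-6-methylhept-5-enoate | CCOP(=O)(OCC)C(CCC=C(C)C)C(=O)OCc1ccccc1
F2 | step 8 | benzyl (2E)-5-{4-(benzyloxy)-3-[(2S)-1-(benzyloxy)propan-2-yl]phenyl}-2-(4-methylpent-3-en-1-yl)pent-2-enoate | C[C@H](COCc1ccccc1)c1cc(CC/C=C(\CCC=C(C)C)C(=O)OCc2ccccc2)ccc1OCc1ccccc1
F3 | step 8 | benzyl (5S,10R,15S)-12,16-bis(benzyloxy)abieta-8,11,13-trien-20-oate | C[C@H](COCc1ccccc1)c1cc2c(cc1OCc1ccccc1)[C@@]1(C(=O)OCc3ccccc3)CCCC(C)(C)[C@@H]1CC2
F4 | step 12 | (5S,7S,10R,15S)-16-acetoxy-12-hydroxyabieta-8,11,13-trien-20,7-olide | CC(=O)OC[C@@H](C)c1cc2c(cc1O)[C@@]13CCCC(C)(C)[C@@H]1C[C@@H]2OC3=O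
F5 | step 12 | (5S,7S,10R,15S)-16-acetoxy-11,12-dioxoabieta-8,13-dien-20,7-olide | CC(=O)OC[C@@H](C)C1=CC2=C(C(=O)C1=O)[C@@]13CCCC(C)(C)[C@@H]1C[C@@H]2OC3=O
F6 | step 7 | methyl 2-[bis(2,2,2-trifluoroethoxy)phosphoryl]-6-methylhept-5-enoate | COC(=O)C(CCC=C(C)C)P(=O)(OCC(F)(F)F)OCC(F)(F)F
F7 | step 7 | methyl (2Z)-5-{4-(benzyloxy)-3-[(2S)-1-(benzyloxy)propan-2-yl]phenyl}-2-(4-methylpent-3-en-1-yl)pent-2-enoate | C[C@H](COCc1ccccc1)c1cc(CC/C=C(/CCC=C(C)C)C(=O)OC)ccc1OCc1ccccc1
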